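Readings and results were computed with made-up constants; noise was put on by code.

I had 3 questions about two flasks, oak and ash, with the same charges and different times. In both, initiator begins chains on free monomer, and free monomer enters chains.

| setting | theta | oak | ash |
|---|---|---|---|
| free monomer | 0.19 M | 0.097 M | 0.097 M |
| initiator | 3.9 mM | 3.9 mM | 3.9 mM |
| remark | run made earlier |  |  |
| time |  | 8.0 min | 30 min |

theta run (percent of the free monomer charged)

| time / s | monomer in chains / % | free monomer / % |
|---|---|---|
| 10.0 | 0.8 | 99.2 |
| 15.0 | 0.2 | 99.2 |
| 25.0 | 1.5 | 99.5 |
| 50.0 | 2.4 | 96.8 |
| 90.0 | 8.2 | 91.1 |

(scatter of a reading: 0.5 percentage points)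

- the average divides the monomer in chains by the number of chains begun, living and dead together
- the earlier runs do not show the number of chains; that part of a forecast is a guess

- which of the two ends with the longer chains by the average number of monomer units in a chain (chains begun, living or dead) ("neither" if they lie within 10%) (oak / ash / neither)
- average number of monomer units in a chain (chains begun, living or dead) at the end, oak
- average number of monomer units in a chain (chains begun, living or dead) at the end, ash

I ordered the time scales, shortest first.

1. The readings end at 90.0 s. The theta flask then still held 91.1% of its free monomer, nearly all of it, so I saw only the start of the run.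

2. The loss read 3.20% at 50.0 s and 8.90% at 90.0 s, so it was speeding up. I took [free monomer] to fall as the exponential of minus the square of t/τ. The last reading gave theta τ = 4.91 min. Theta has the initiator charge of oak and ash, but more free monomer. I assumed that chains start at a rate proportional to [free monomer][initiator]. At a fixed initiator charge, τ squared then goes as one over the free monomer charged, so I took τ = 6.88 min for oak and ash.

3. Oak's 8.0 min is longer than this τ, and the law put 74.2% of its free monomer in chains, far beyond the readings. Ash's 30 min is longer still, and the law gave >99.9%.

4. The readings do not show the use of initiator, so I removed time. I assumed each chain begun takes one initiator. Dividing the rate of entry into chains by the rate of chain starts cancels time. Oak and ash both have 24.9: this is the charge ratio, free monomer charged per initiator charged. The length (number-average degree of polymerisation) is then the charge ratio times X/f, where X is the share of free monomer charged now in chains and f the share of initiator used. Chains exceed the charge ratio when X exceeds f.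

5. With X near its ceiling, I expected ash at 24.9 or longer. The order depended on f, so I left it open.

The forecast chose oak, with 60 (18 to 400) for oak and 35 (24 to 200) for ash, because “chains keep starting, so oak is probably longer”.

The flasks gave ash as the longer: oak 22.4, ash 30.8.

    monomer in chains → over-reaction product (k = 1.49 × 10⁻⁶ s⁻¹)
    free monomer + initiator → living end + monomer in chains (k = 0.0248 L mol⁻¹ s⁻¹)
    free monomer + living end → monomer in chains + living end, rate k3*[living end]*[free monomer] (k = 1.23 L mol⁻¹ s⁻¹)
    living end → dead end (k = 9.71 × 10⁻⁴ s⁻¹)

At 8.00 min, while initiator was still beginning chains and living ends were taking up free monomer, oak had X = 52.7%, lower than f = 58.5%, and its length stood below the charge ratio. At 30.0 min, ash had X = 94.0%, higher than f = 76.0%, which gives 30.8. A neighbour flask, the same as ash but with 0.24 M of free monomer, has a charge ratio of 61.5, X = 97.1% and f = 92.3%, which gives 64.7; the flask stood at 64.7.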